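# Grevirobstol B by a macrocyclizing ketene-acetal diene–alkynoate Diels–Alder benzannulation

## The problem

Grevirobstol B (24) is a 22-membered cyclophane without a stereocentre. Its two benzene rings are joined once through a diaryl ether oxygen and once through an unbranched chain of sixteen methylene groups. Ring A carries OH at C1, the chain at C3 and the ether oxygen at C5. Ring B carries the ether oxygen at C1, OH at C2 and C4, and the chain at C6.

With nothing to control stereochemically, the difficulties are the ring closure and the ether. The ring B oxygen sits between the C2 oxygen and the C6 chain on an electron-rich ring, so ring B is a poor electrophile and a hindered nucleophile for direct arylation. Ring A is meta-substituted throughout and has no activating group for substitution at C5. The C16 tether has no functional handle and must be assembled linearly from simple pieces.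

Ring B is a hydroquinone-type monoether (C1 O para to C4 OH) and is easily oxidised once its phenols are free. Both ring B oxygens are therefore best carried as methyl ethers to the last step, and oxidants are best avoided late.

The enabling feature is ring A. C1 OH and C5 O meta to each other, with carbon at C3, is the pattern of an orsellinate. C4–C5–C6–C1 can therefore come from a 1,1,3-trioxygenated butadiene and C2–C3 from an alk-2-ynoate. The carboxyl of that ynoate ends at C2, ortho to the C1 OH and para to the C5 oxygen, and can be removed afterwards. The C5 oxygen of the diene can be the ring B phenol oxygen, attached earlier by conjugate addition to a linear ynoate, where crowding matters little.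

## Retrosynthesis

**24 ⇒ 23 ⇒ 22.** The two ring B methyl ethers are cut last (23), and before that the C2–CO2H bond of ring A (22). The carboxyl is a traceless activating group: a 2-hydroxy-4-aryloxy-6-alkylbenzoic acid is set up for protodecarboxylation. Neither step touches the skeleton, and the forward reactions only need to spare a diaryl ether.

**22 ⇒ 19 (key disconnection).** C3–C4 and C1–C2 of ring A are cut in a retro-[4+2]. This opens ring A and the 22-membered ring together and leads to acyclic 19, a silyl ketene-acetal diene on the ring B oxygen with a silyl alk-2-ynoate at the chain end. The neighbouring cuts are weaker. Cutting the ether O–C5(ring A) bond would require arylation of the hindered ring B phenol. Cutting a chain C–C bond would still require that diaryl ether first. The forward reaction must be regioselective (diene CH2 terminus to alkyne β-carbon) and must cyclize rather than oligomerize; it passes through cycloadduct 20 and bis-silyl arene 21.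

**19 ⇒ 17.** Two O–Si bonds are cut, giving acid-ester 17. The dienophile is carried as a free alkynoic acid, not as a methyl ester, for a mechanistic reason. An alkynoate ester has a propargylic CH2 as acidic as the γ-methyl of the vinylogous ester, and an amide base would not distinguish them. As the lithium carboxylate (in dianion 18) the alkynoate is protected from deprotonation, and silylation then turns it into a silyl ester, which is electronically an ordinary alkynoate. A later saponification is also saved, because work-up of the cycloaddition gives acid 22 directly.

**17 ⇒ 15.** The C–CO2H bond at the alkyne terminus is cut (via cesium salt 16). Catalytic C–H carboxylation with CO2 and a carbonate base is preferred to acetylide/chloroformate chemistry, because organolithium bases would attack the vinylogous ester already in 15.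

**15 ⇒ 13 + 14.** The O–C(vinyl) bond is cut: phenol 13 adds to methyl but-2-ynoate (14). This is where the hindered ring B oxygen is attached, at an sp carbon. Doing it while the chain end is still an unactivated terminal alkyne leaves the phenoxide only one acceptor.

**13 ⇒ 11 ⇒ 9.** The phenol C–O bond is traced to a formyl group (Dakin oxidation through formate 12), and the formyl group to Vilsmeier formylation of the 5-alkylresorcinol dimethyl ether 9 (through iminium salt 10). This pair is chosen because ortho-metalation of 9 would go between the two methoxy groups, whereas electrophilic formylation goes ortho to the chain.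

**9 ⇒ 8 ⇒ 7.** The alkyne is cut back by one carbon to aldehyde 8 and then to alcohol 7. The aldehyde carbon becomes C3 of ring A, so the chain length is fixed here.

**7 ⇒ 6 ⇒ 3 + 4; 3 ⇒ 1 + 2.** The benzylic C–C bond is cut as a Wittig alkene (6, via ylide 5) between 3,5-dimethoxybenzaldehyde (4) and the phosphonium salt 3 from 16-bromohexadecan-1-ol (1) and triphenylphosphine (2). Fifteen methylenes of 1 plus the aldehyde carbon of 4 give the sixteen CH2 groups, and the carbinol carbon of 1 becomes ring A C3.

## Roads not taken

**Alternative 1:** The cut is the benzylic C=C next to ring B for the macrocycle, with the diaryl ether made first by SNAr on a ring B fluoride activated by an ortho-formyl group. In the forward key step the seco phosphonium aldehyde is added slowly to KN(SiMe3)2 at high dilution; the ylide condenses with the ring B formyl group and gives macrocyclic styrene A1 as an E/Z mixture, erased by hydrogenation.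
- Merits: the formyl group serves twice, and Wittig macrocyclization is a fast, irreversible ionic closure well established for large rings.
- Weak points: SNAr needs an electron-poor ring B, so A1 lacks the C4 oxygen. That oxygen would have to be introduced on the macrocycle by electrophilic substitution and oxidation, in competition with ring A, which is at least as electron-rich.
- Comparison: the ring closure of Alternative 1 is better precedented than a macrocyclizing cycloaddition. Against that, the chosen plan has every oxygen in place before ring closure and ends with only a decarboxylation and a demethylation.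

**Alternative 2:** The cut is the O–C5(ring A) bond with ring A at the cyclohexenone oxidation level. In the forward key step the ring B phenoxide (Cs2CO3, high dilution) adds to the β-carbon of a tethered 3-chlorocyclohex-2-enone and expels chloride, giving the macrocyclic vinylogous ester A2 (racemate).
- Merits: vinylogous acyl substitution tolerates a hindered phenoxide and is fast; 5-alkylcyclohexane-1,3-diones are classical products of enone–malonate chemistry.
- Weak points: A2 must still be dehydrogenated to a phenol. Halogenation–elimination or oxidative dehydrogenation would have to spare the electron-rich ring B. Unveiling the ring B phenol while a dione or chloroenone is present in the same molecule also constrains the order of steps.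
- Comparison: the macrocyclization of Alternative 2 is probably the more dependable of the two. The chosen plan delivers ring A aromatic and correctly oxygenated in the ring-closing step and needs no oxidation afterwards.

**Alternative 3:** Two bonds of ring B are cut (C1–C6 and C2–C3), and ring B is built on the ether oxygen. In the forward key step, NaOMe in methanol at high dilution lets the aryloxymalonate anion add to the enone β-carbon, closing the 22-membered ring; the methyl ketone enolate then condenses onto one ester and gives A3 as a mixture of diastereomers and enol tautomers.
- Merits: the hindered phenol never appears; the ether oxygen is alkylated on the unhindered ring A phenol, and the 1,2,4-oxygenation of ring B comes from carbonyl chemistry.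
- Weak points: the ring-closing Michael addition forms a fully substituted carbon and is reversible under methoxide. A3 then needs loss of the angular ester and a dehydrogenation, again in the presence of an electron-rich aryl ether.
- Comparison: Alternative 3 is the only plan that avoids the hindered phenol as a nucleophile altogether. The chosen plan uses it only in an oxa-Michael addition at a linear ynoate and needs no redox adjustment after the macrocycle is formed.

Key step: step 11

## Route

Remark: 16-bromohexadecan-1-ol is taken as the commercial C16 unit. Alkene 6 is drawn as the expected (Z) major isomer and 15–17 as (E) isomers; neither geometry reaches the target, and the ketene acetal geometry of 18, 19 and F1 is left undefined.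

Step 1
Reactants: 1 16-bromohexadecan-1-ol; 2 triphenylphosphine
Product: 3 (16-hydroxyhexadecyl)triphenylphosphonium bromide
Conditions: MeCN, reflux
Reagents that add atoms: none
Why: SN2 quaternization of triphenylphosphine by a primary bromide; the free hydroxyl does not interfere.

Step 2
Reactants: 3 (16-hydroxyhexadecyl)triphenylphosphonium bromide; 4 3,5-dimethoxybenzaldehyde
Product: 6 (Z)-17-(3,5-dimethoxyphenyl)heptadec-16-en-1-ol (Z major, mixture used), via ylide alkoxide 5 (not isolated)
Conditions: NaN(SiMe3)2 (2.2 equiv), THF, 0 °C; then 4, −78 °C → rt; aqueous work-up
Reagents that add atoms: none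
Why: Wittig olefination; the second equivalent of base is taken up by the hydroxyl, and the non-stabilized ylide should give mainly the Z alkene, whose geometry is removed in step 3.

Step 3
Reactants: 6 (Z)-17-(3,5-dimethoxyphenyl)heptadec-16-en-1-ol
Product: 7 17-(3,5-dimethoxyphenyl)heptadecan-1-ol
Conditions: H2 (1 atm), Pd/C, EtOAc, rt
Reagents that add atoms: none
Why: heterogeneous catalytic hydrogenation of a styrenyl alkene; aryl ethers and the primary alcohol are inert.

Step 4
Reactants: 7 17-(3,5-dimethoxyphenyl)heptadecan-1-ol
Product: 8 17-(3,5-dimethoxyphenyl)heptadecanal
Conditions: Dess–Martin periodinane, CH2Cl2, rt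
Reagents that add atoms: none
Why: Dess–Martin oxidation stops at the aldehyde under near-neutral conditions; the arene has no free phenol that could be oxidised.

Step 5
Reactants: 8 17-(3,5-dimethoxyphenyl)heptadecanal
Product: 9 1,3-dimethoxy-5-(octadec-17-yn-1-yl)benzene
Conditions: dimethyl (1-diazo-2-oxopropyl)phosphonate, K2CO3, MeOH–THF, rt
Reagents that add atoms: dimethyl (1-diazo-2-oxopropyl)phosphonate, COP(=O)(OC)C(=[N+]=[N-])C(C)=O
Why: Seyferth–Gilbert homologation in the Ohira–Bestmann variant converts the aldehyde into a terminal alkyne with one added carbon; the former aldehyde carbon becomes the internal alkyne carbon (later C3 of ring A).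

Step 6
Reactants: 9 1,3-dimethoxy-5-(octadec-17-yn-1-yl)benzene
Product: 11 2,4-dimethoxy-6-(octadec-17-yn-1-yl)benzaldehyde, via aryl iminium chloride 10 (not isolated)
Conditions: POCl3, DMF, 0 → 60 °C; then H2O
Reagents that add atoms: N,N-dimethylformamide, CN(C)C=O; water, O
Why: Vilsmeier–Haack formylation of a 5-alkylresorcinol dimethyl ether should go para to one methoxy group and ortho to the chain, not into the crowded position between the two methoxy groups; an unactivated terminal alkyne is not attacked by the chloroiminium ion.

Step 7
Reactants: 11 2,4-dimethoxy-6-(octadec-17-yn-1-yl)benzaldehyde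
Product: 13 2,4-dimethoxy-6-(octadec-17-yn-1-yl)phenol, via aryl formate 12 (not isolated)
Conditions: mCPBA, CH2Cl2, 0 °C → rt; then K2CO3 (cat.), MeOH, rt
Reagents that add atoms: 3-chloroperbenzoic acid, OOC(=O)c1cccc(Cl)c1
Why: Dakin-type Baeyer–Villiger oxidation, in which the electron-rich aryl group migrates to give the formate, followed by methanolysis; the alkyne is not epoxidised under these conditions, and the phenol is handled under argon.

Step 8
Reactants: 13 2,4-dimethoxy-6-(octadec-17-yn-1-yl)phenol; 14 methyl but-2-ynoate
Product: 15 methyl (E)-3-[2,4-dimethoxy-6-(octadec-17-yn-1-yl)phenoxy]but-2-enoate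
Conditions: Cs2CO3 (cat.), DMF, 50 °C, Ar
Reagents that add atoms: none
Why: oxa-Michael addition of the phenoxide to the alk-2-ynoate; attack at a linear sp carbon tolerates the two ortho substituents, the terminal alkyne is not an acceptor, and the (E)-3-aryloxycrotonate is the expected thermodynamic product.

Step 9
Reactants: 15 methyl (E)-3-[2,4-dimethoxy-6-(octadec-17-yn-1-yl)phenoxy]but-2-enoate
Product: 17 19-{3,5-dimethoxy-2-[(E)-(4-methoxy-4-oxobut-2-en-2-yl)oxy]phenyl}nonadec-2-ynoic acid, via cesium alkynoate 16 (not isolated)
Conditions: CO2 (1 atm), AgI (cat.), Cs2CO3, DMF, 50 °C; then 1 M HCl, 0 °C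
Reagents that add atoms: carbon dioxide, O=C=O
Why: silver-catalysed C–H carboxylation of a terminal alkyne with CO2 and a carbonate base, a method that tolerates esters; cold acidification releases the alk-2-ynoic acid.

Step 10
Reactants: 17 19-{3,5-dimethoxy-2-[(E)-(4-methoxy-4-oxobut-2-en-2-yl)oxy]phenyl}nonadec-2-ynoic acid
Product: 19 trimethylsilyl 19-{3,5-dimethoxy-2-[(4-methoxy-4-trimethylsilyloxybuta-1,3-dien-2-yl)oxy]phenyl}nonadec-2-ynoate, via dilithium carboxylate dienolate 18 (not isolated)
Conditions: LiN(iPr)2 (2.1 equiv), THF, −78 °C; then Me3SiCl (2.3 equiv), −78 °C → rt; volatiles removed, pentane, filtration under Ar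
Reagents that add atoms: chlorotrimethylsilane, C[Si](C)(C)Cl
Why: γ-deprotonation and O-silylation of a 3-oxygenated crotonate, as in the preparation of 1,3-dialkoxy-1-silyloxybutadienes from 3-alkoxycrotonates; the first equivalent of base forms the lithium carboxylate, which should resist propargylic deprotonation at −78 °C, and the silyl chloride then caps both oxygens so that the alkynoate becomes a silyl ester.

Step 11
Reactants: 19 trimethylsilyl 19-{3,5-dimethoxy-2-[(4-methoxy-4-trimethylsilyloxybuta-1,3-dien-2-yl)oxy]phenyl}nonadec-2-ynoate
Product: 22 macrocyclic salicylic acid (grevirobstol B skeleton with ring B C2 and C4 as methyl ethers and CO2H at ring A C2, between the C1 OH and the C3 chain), via cyclohexadiene cycloadduct 20 (not isolated), via bis(trimethylsilyl) arene 21 (not isolated)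
Conditions: toluene (1 mM, slow addition), 130 °C, sealed vessel; then 1 M HCl, THF, rt
Reagents that add atoms: none
Why: A thermal normal-demand [4+2] cycloaddition joins the electron-rich silyl ketene-acetal diene to the silyl alkynoate; the bond from the nucleophilic CH2 terminus to the alkyne β-carbon (C3–C4 of ring A) is the more advanced and the acetal carbon–α-carbon bond (C1–C2) forms in the same event. The closest known reaction types are the Diels–Alder/aromatization of 1,1,3-trioxygenated ketene-acetal dienes with alk-2-ynoates to resorcylates and macrocyclizing intramolecular Diels–Alder reactions with the tether on the diene 2-position. Ring A closes as the six-membered ring of the cycloaddition, and the 22-membered ring closes through the C3–C4 bond in the bridged (type 2) mode, the tether running from the diene C2 oxygen to the alkyne β-carbon, so that ring A becomes meta-bridged. Cycloadduct 20 should lose methanol from the acetal carbon and the ring CH2 to give arene 21; the aryloxy group sits on an sp2 carbon and cannot be eliminated. The only stereocentre, the acetal carbon of 20, disappears on aromatization, so no stereocontrol is required. Aqueous acid then cleaves the silyl ether and the silyl ester to give 22. The step needs regioselectivity, which the polarity match of the diene CH2 terminus with the alkynoate β-carbon secures, and ring closure over oligomerization, which only high dilution and slow addition can secure because the chain has no conformational bias.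

Step 12
Reactants: 22 macrocyclic salicylic acid
Product: 23 grevirobstol B ring B 2,4-di-O-methyl ether (ring A: C1 OH, C3 chain, C5 O-aryl)
Conditions: Ag2CO3 (cat.), AcOH (cat.), DMSO, 120 °C
Reagents that add atoms: none
Why: protodecarboxylation of a benzoic acid substituted at both ortho positions, with an ortho hydroxyl and a para aryloxy group that favour ipso protonation; the silver-catalysed variant is known for ortho-substituted benzoic acids.

Step 13
Reactants: 23 grevirobstol B ring B 2,4-di-O-methyl ether
Product: 24 grevirobstol B
Conditions: BBr3, CH2Cl2, −78 °C → rt; then H2O, under Ar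
Reagents that add atoms: none
Why: Lewis-acid cleavage of aryl methyl ethers with BBr3; the diaryl ether has no alkyl C–O bond to cleave, and non-oxidative conditions protect the hydroquinone-type ring B.

## Compound list

1 | 16-bromohexadecan-1-ol | OCCCCCCCCCCCCCCCCBr | starting material
2 | triphenylphosphine | c1ccc(cc1)P(c1ccccc1)c1ccccc1 | starting material
3 | (16-hydroxyhexadecyl)triphenylphosphonium bromide | OCCCCCCCCCCCCCCCC[P+](c1ccccc1)(c1ccccc1)c1ccccc1.[Br-] | intermediate
4 | 3,5-dimethoxybenzaldehyde | COc1cc(C=O)cc(OC)c1 | starting material
5 | sodium alkoxide of the ylide, 16-(triphenylphosphoranylidene)hexadecan-1-olate | [Na+].[O-]CCCCCCCCCCCCCCCC=P(c1ccccc1)(c1ccccc1)c1ccccc1 | intermediate (not isolated)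
6 | (Z)-17-(3,5-dimethoxyphenyl)heptadec-16-en-1-ol (Z major, E/Z mixture) | OCCCCCCCCCCCCCCC/C=C\c1cc(OC)cc(OC)c1 | intermediate
7 | 17-(3,5-dimethoxyphenyl)heptadecan-1-ol | OCCCCCCCCCCCCCCCCCc1cc(OC)cc(OC)c1 | intermediate
8 | 17-(3,5-dimethoxyphenyl)heptadecanal | O=CCCCCCCCCCCCCCCCCc1cc(OC)cc(OC)c1 | intermediate
9 | 1,3-dimethoxy-5-(octadec-17-yn-1-yl)benzene | C#CCCCCCCCCCCCCCCCCc1cc(OC)cc(OC)c1 | intermediate
10 | N-{[2,4-dimethoxy-6-(octadec-17-yn-1-yl)phenyl]methylidene}-N-methylmethanaminium chloride | C#CCCCCCCCCCCCCCCCCc1cc(OC)cc(OC)c1C=[N+](C)C.[Cl-] | intermediate (not isolated)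
11 | 2,4-dimethoxy-6-(octadec-17-yn-1-yl)benzaldehyde | C#CCCCCCCCCCCCCCCCCc1cc(OC)cc(OC)c1C=O | intermediate
12 | 2,4-dimethoxy-6-(octadec-17-yn-1-yl)phenyl formate | C#CCCCCCCCCCCCCCCCCc1cc(OC)cc(OC)c1OC=O | intermediate (not isolated)
13 | 2,4-dimethoxy-6-(octadec-17-yn-1-yl)phenol | C#CCCCCCCCCCCCCCCCCc1cc(OC)cc(OC)c1O | intermediate
14 | methyl but-2-ynoate | CC#CC(=O)OC | starting material
15 | methyl (E)-3-[2,4-dimethoxy-6-(octadec-17-yn-1-yl)phenoxy]but-2-enoate | C#CCCCCCCCCCCCCCCCCc1cc(OC)cc(OC)c1O/C(C)=C/C(=O)OC | intermediate
16 | cesium 19-{3,5-dimethoxy-2-[(E)-(4-methoxy-4-oxobut-2-en-2-yl)oxy]phenyl}nonadec-2-ynoate | [Cs+].[O-]C(=O)C#CCCCCCCCCCCCCCCCCc1cc(OC)cc(OC)c1O/C(C)=C/C(=O)OC | intermediate (not isolated)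
17 | 19-{3,5-dimethoxy-2-[(E)-(4-methoxy-4-oxobut-2-en-2-yl)oxy]phenyl}nonadec-2-ynoic acid | OC(=O)C#CCCCCCCCCCCCCCCCCc1cc(OC)cc(OC)c1O/C(C)=C/C(=O)OC | intermediate
18 | dilithium carboxylate dienolate of 17 | [Li+].[Li+].[O-]C(=O)C#CCCCCCCCCCCCCCCCCc1cc(OC)cc(OC)c1OC(=C)C=C(OC)[O-] | intermediate (not isolated)
19 | trimethylsilyl 19-{3,5-dimethoxy-2-[(4-methoxy-4-trimethylsilyloxybuta-1,3-dien-2-yl)oxy]phenyl}nonadec-2-ynoate | C[Si](C)(C)OC(=O)C#CCCCCCCCCCCCCCCCCc1cc(OC)cc(OC)c1OC(=C)C=C(OC)O[Si](C)(C)C | intermediate
20 | macrocyclic cyclohexa-1,4-diene cycloadduct (racemic; acetal carbon with OMe and OSiMe3, silyl ester on the adjacent sp2 carbon) | COC1(O[Si](C)(C)C)C=C2CC(CCCCCCCCCCCCCCCCc3cc(OC)cc(OC)c3O2)=C1C(=O)O[Si](C)(C)C | intermediate (not isolated)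
21 | trimethylsilyl ester and ring A C1 trimethylsilyl ether of 22 | C[Si](C)(C)OC(=O)c1c(O[Si](C)(C)C)cc2cc1CCCCCCCCCCCCCCCCc1cc(OC)cc(OC)c1O2 | intermediate (not isolated)
22 | macrocyclic salicylic acid (ring A: C1 OH, C2 CO2H, C3 chain, C5 O-aryl; ring B: C2 and C4 OMe) | OC(=O)c1c(O)cc2cc1CCCCCCCCCCCCCCCCc1cc(OC)cc(OC)c1O2 | intermediate
23 | grevirobstol B ring B 2,4-di-O-methyl ether | Oc1cc2cc(c1)Oc1c(OC)cc(OC)cc1CCCCCCCCCCCCCCCC2 | intermediate
24 | grevirobstol B | Oc1cc2cc(c1)Oc1c(O)cc(O)cc1CCCCCCCCCCCCCCCC2 | target

## Step count and risks

Total: 13 steps. Longest linear sequence: 13 steps (from 1).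

**Step 11 (key step).** At the dilution needed to suppress oligomerization the cycloaddition is slow, and unimolecular decay of the diene may outrun it: oxygen-to-carbon silyl migration, hydrogen shift, protodesilylation by traces of acid, or addition of residual amine to the alkynoate. At higher concentration, intermolecular cycloaddition would dominate. The fallback sets out from 17 and returns at 22; it closes the large ring by silylation and runs the cycloaddition across a short temporary tether. Dianion 18 is generated as in step 10 and added slowly at high dilution to iPr2SiCl2 (1 equiv) in THF, so that one silicon is bonded to both the carboxylate oxygen and the ketene acetal oxygen. This should give the 28-membered cyclic diisopropylsilylene (silyl ester and silyl ketene acetal sharing one silicon) F1. On heating in toluene the acetal carbon and the alkyne α-carbon are only four atoms apart (O–Si–O–C=O), as in temporary silicon-tethered intramolecular Diels–Alder reactions, and the same two bonds should form to give the silicon-bridged cycloadduct F2. Loss of methanol would give the 2,2-diisopropyl-4H-1,3,2-benzodioxasilin-4-one F3, and aqueous HCl in THF would cleave the silylene to give 22.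

**Step 10.** Metalation may be unselective: competing deprotonation at the propargylic CH2 of the lithium alkynoate (leading to allenes), carbon silylation in place of oxygen silylation, or hydrolysis of the ketene acetal during salt removal. The fallback sets out from 17 and returns at 19; it replaces amide-base enolization by soft enolization with Me3SiOTf and Et3N in ether at 0 °C. The acid is capped first as its silyl ester. The vinylogous ester, the more Lewis-basic carbonyl, is then O-silylated and loses a γ-proton to the amine, so no carbanion is formed next to the alkynoate.

**Step 9.** The carboxylation is reversible and may stop short; the alkynoate may lose CO2 again on acidification and isolation; adventitious hydroxide in Cs2CO3/DMF may cleave the aryloxycrotonate. The fallback sets out from 13 and returns at 17; it carboxylates before the ester is present. Phenol 13 is treated with n-BuLi (2.2 equiv) in THF at −78 °C and then CO2, giving after acidification 19-(2-hydroxy-3,5-dimethoxyphenyl)nonadec-2-ynoic acid F4. Its dianion (Cs2CO3, 2.2 equiv, DMF) adds through the phenoxide to 14, the carboxylate-bearing alkyne being deactivated as an acceptor, and acidification gives 17.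

**Step 8.** The hindered phenoxide may add slowly to the β-methyl-bearing alkyne carbon, while base isomerizes 14 to the allenoate and the electron-rich phenoxide is oxidised by air. The fallback sets out from 13 and returns at 15; it replaces conjugate addition to an alkyne by addition–elimination at an sp2 carbon, using methyl (E)-3-chlorobut-2-enoate with K2CO3 in DMF.

## Further compounds

F1 | step 11 | 28-membered cyclic diisopropylsilylene of 18 (silicon bonded to the carboxylate oxygen and to the ketene acetal oxygen) | COC1=CC(=C)Oc2c(OC)cc(OC)cc2CCCCCCCCCCCCCCCCC#CC(=O)O[Si](C(C)C)(C(C)C)O1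
F2 | step 11 | silicon-bridged cyclohexa-1,4-diene cycloadduct (racemic) | COC12C=C3CC(=C1C(=O)O[Si](C(C)C)(C(C)C)O2)CCCCCCCCCCCCCCCCc1cc(OC)cc(OC)c1O3
F3 | step 11 | macrocyclic 2,2-diisopropyl-4H-1,3,2-benzodioxasilin-4-one (cyclic silylene of 22) | CC(C)[Si]1(C(C)C)OC(=O)c2c(O1)cc3cc2CCCCCCCCCCCCCCCCc2cc(OC)cc(OC)c2O3
F0 | step 10 | none | none
F4 | step 9 | 19-(2-hydroxy-3,5-dimethoxyphenyl)nonadec-2-ynoic acid | OC(=O)C#CCCCCCCCCCCCCCCCCc1cc(OC)cc(OC)c1O
F0 | step 8 | none | none
A1 | alternative 1 | macrocyclic styrene lacking the ring B C4 oxygen (E/Z mixture) | COc1cccc2c1Oc1cc(OC)cc(c1)CCCCCCCCCCCCCCC=C2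
A2 | alternative 2 | macrocyclic 3-aryloxy-5-alkylcyclohex-2-enone (racemate) | O=C1C=C2CC(C1)CCCCCCCCCCCCCCCCc1cc(OC)cc(OC)c1O2
A3 | alternative 3 | macrocyclic methyl 1-aryloxy-6-alkyl-2,4-dioxocyclohexane-1-carboxylate (mixture of diastereomers and enol tautomers) | COc1cc2cc(c1)OC1(C(=O)OC)C(=O)CC(=O)CC1CCCCCCCCCCCCCCCC2
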